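**Strategy.** The route rests on cutting the C3–O and C4–O bonds of ring C back to the C3=C4 alkene of a (2S)-flav-3-ene. The target carries oxygen on the adjacent carbons C3 and C4 of ring C, with the C3 oxygen trans to the ring B aryl group at C2. OsO4 syn-dihydroxylation on the face opposite that aryl group installs both oxygens and the C3 configuration in one operation, relayed from C2. The precursor is a 2-aryl-2H-chromene with ring A as its 5,6,7-trimethyl ether and the ring B hydroquinone as its dibenzyl ether, made by enantioselective arylation of a chromene acetal. Selective C4 oxidation, O3-methylation and global unmasking finish the synthesis.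

Key step: step 7

Assumption: the sense of induction of the tartaric acid monoamide catalyst in step 6 is to be fixed by a trial run; whichever enantiomer (both derive from commercial tartaric acid) gives the (2S)-flavene 13 is used.

Remark: the spatial arrangement at C2 does not change after step 6. The descriptor changes from 2S in 13 to 2R from 15 onward only because C3, once it bears oxygen, outranks the aryl carbon. In 15 the aryl group lies on one face of ring C and both hydroxyls on the other, as anti attack on 13 requires. The C4 centre made in step 7 is removed again in step 8.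

**Step 1**
Reactants: 1 3,4,5-trimethoxyphenol
Product: 3 5,6,7-trimethoxycoumarin (5,6,7-trimethoxy-2H-chromen-2-one), via (Z)-hydroxycinnamate ester 2 (not isolated)
Conditions: ethyl propiolate (2 equiv), Pd(OAc)2 (5 mol %), NaOAc (20 mol %), HCO2H, rt
Reagents that add atoms: ethyl propiolate, C#CC(=O)OCC
Why: Palladium-catalysed hydroarylation of the alkynoate by the electron-rich phenol (a coumarin annulation of the Pechmann type) should form the aryl–C4 bond at one of the two equivalent positions ortho to the hydroxyl, which are the only free ring positions, and the (Z)-cinnamate 2 then lactonises in the flask without creating a stereocentre.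

**Step 2**
Reactants: 3 5,6,7-trimethoxycoumarin
Product: 5 2-ethoxy-5,6,7-trimethoxy-2H-chromene (racemic acetal), via lactol 4 (not isolated)
Conditions: i-Bu2AlH (1.1 equiv), CH2Cl2, −78 °C; aq. KNaC4H4O6 work-up; crude 4, EtOH, PPTS (cat.), rt
Reagents that add atoms: ethanol, CCO
Why: Half-reduction of the lactone should stop at the aluminium-bound hemiacetal at −78 °C to give lactol 4, which exchanges hydroxyl for ethoxy under mild acid through the stabilised benzopyrylium ion (lactone partial reduction, then acid-catalysed acetal formation), the new C2 centre being racemic and erased in step 6.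

**Step 3**
Reactants: 6 2-methoxyhydroquinone
Product: 7 1,4-bis(benzyloxy)-2-methoxybenzene
Conditions: BnBr (2.3 equiv), K2CO3 (3 equiv), DMF, N2, rt → 50 °C
Reagents that add atoms: benzyl bromide, BrCc1ccccc1
Why: Williamson ether synthesis on both phenoxides should proceed cleanly under nitrogen, which protects the air-sensitive hydroquinone anion until it is capped.

**Step 4**
Reactants: 7 1,4-bis(benzyloxy)-2-methoxybenzene
Product: 8 1,4-bis(benzyloxy)-2-bromo-5-methoxybenzene
Conditions: NBS (1.05 equiv), MeCN, 0 °C, dark
Reagents that add atoms: N-bromosuccinimide, O=C1CCC(=O)N1Br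
Why: Electrophilic aromatic bromination should occur at the one position that is para to the methoxy group, ortho to a benzyloxy group and not flanked by two substituents, as is general for 1,2,4-trialkoxybenzenes.

**Step 5**
Reactants: 8 1,4-bis(benzyloxy)-2-bromo-5-methoxybenzene
Product: 11 [2,5-bis(benzyloxy)-4-methoxyphenyl]boronic acid, via aryllithium 9 (not isolated), via lithium aryltriisopropoxyborate 10 (not isolated)
Conditions: n-BuLi (1.05 equiv), THF, −78 °C; B(Oi-Pr)3 (1.5 equiv), −78 °C → rt; 1 M HCl, 0 °C
Reagents that add atoms: triisopropyl borate, CC(C)OB(OC(C)C)OC(C)C; water, O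
Why: Bromine–lithium exchange at −78 °C is faster than deprotonation or attack on the benzyl ethers, and the aryllithium 9 is trapped by the borate as the ate complex 10, which dilute acid hydrolyses to the boronic acid (lithiation–borylation).

**Step 6**
Reactants: 5 2-ethoxy-5,6,7-trimethoxy-2H-chromene; 11 [2,5-bis(benzyloxy)-4-methoxyphenyl]boronic acid
Product: 13 (2S)-2-[2,5-bis(benzyloxy)-4-methoxyphenyl]-5,6,7-trimethoxy-2H-chromene, via diethyl arylboronate 12 (not isolated)
Conditions: 11, EtOH, 3 Å MS, evaporation (→ 12); then 5, 4-(dibenzylamino)-2,3-dihydroxy-4-oxobutanoic acid (single enantiomer, 10 mol %), Yb(OTf)3 (5 mol %), EtOAc, −20 → 4 °C, dark; Et3N-buffered silica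
Reagents that add atoms: none
Why: Yb(OTf)3 should ionise the acetal to the 5,6,7-trimethoxybenzopyrylium ion while the boronate exchanges its ethoxy groups for the chiral α-hydroxy acid, and the resulting chiral boronate complex transfers the aryl group to C2 of the ion pair on one enantiotopic face, so the C2 stereocentre is set by the catalyst (enantioselective Petasis-type boronate addition to a chromene acetal under chiral Brønsted acid and lanthanide triflate co-catalysis, the non-oxidising trivalent ytterbium salt being chosen to spare the electron-rich rings).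

**Step 7**
Reactants: 13 (2S)-2-[2,5-bis(benzyloxy)-4-methoxyphenyl]-5,6,7-trimethoxy-2H-chromene
Product: 15 (2R,3S,4S)-2-[2,5-bis(benzyloxy)-4-methoxyphenyl]-5,6,7-trimethoxy-3,4-dihydro-2H-chromene-3,4-diol (2,3-trans-3,4-cis), via cyclic osmate ester 14 (not isolated)
Conditions: OsO4 (2 mol %), NMO (1.5 equiv), acetone–H2O (10:1), 0 °C → rt, dark; aq. Na2SO3
Reagents that add atoms: osmium tetroxide, O=[Os](=O)(=O)=O (catalytic carrier of both oxygen atoms); N-methylmorpholine N-oxide, C[N+]1([O-])CCOCC1; water, O
Why: OsO4 adds across the C3=C4 bond in a concerted, suprafacial [3+2] cycloaddition to give the hexavalent osmium glycolate 14, which water hydrolyses to the diol while N-methylmorpholine N-oxide returns osmium to the octavalent state. The closest known reaction is the catalytic OsO4 dihydroxylation of 2-substituted 2H-chromenes and flav-3-enes, which gives 2,3-trans-3,4-cis flavan-3,4-diols. No ring of the product is closed; the five-membered osmate ring is transient. C3 and C4 are both fixed by the face of attack: the aryl group on the neighbouring sp3 carbon C2 covers one face of the nearly flat C3=C4–ring A styrene unit, so osmium approaches from the other face and both hydroxyls end up cis to each other and trans to the aryl group (3S,4S). The step needs diastereofacial selectivity only, and the C2 substituent with its ortho-benzyloxy group secures it; chemoselectivity is not at issue because C3=C4 is the only alkene and the aryl and benzyl ethers are inert to OsO4.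

**Step 8**
Reactants: 15 (2R,3S,4S)-2-[2,5-bis(benzyloxy)-4-methoxyphenyl]-5,6,7-trimethoxy-3,4-dihydro-2H-chromene-3,4-diol
Product: 16 (2R,3R)-2-[2,5-bis(benzyloxy)-4-methoxyphenyl]-3-hydroxy-5,6,7-trimethoxy-2,3-dihydro-4H-chromen-4-one
Conditions: DDQ (1.1 equiv), CH2Cl2, 0 °C → rt
Reagents that add atoms: none
Why: DDQ should remove hydride from C4–H, the only carbinol C–H that is benzylic to ring A and activated by its ortho and para oxygen substituents and by the hydroxyl on the same carbon, so the C4 alcohol gives the aryl ketone while the C3 alcohol and the C2 and C3 centres are untouched (DDQ oxidation of an electron-rich benzylic alcohol, which also avoids the glycol cleavage that metal-oxide oxidants can cause with cis-diols).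

**Step 9**
Reactants: 16 (2R,3R)-2-[2,5-bis(benzyloxy)-4-methoxyphenyl]-3-hydroxy-5,6,7-trimethoxy-2,3-dihydro-4H-chromen-4-one
Product: 17 (2R,3R)-2-[2,5-bis(benzyloxy)-4-methoxyphenyl]-3,5,6,7-tetramethoxy-2,3-dihydro-4H-chromen-4-one
Conditions: Me3OBF4 (3 equiv), 1,8-bis(dimethylamino)naphthalene (3.5 equiv), 4 Å MS, CH2Cl2, 0 °C → rt
Reagents that add atoms: trimethyloxonium tetrafluoroborate, C[O+](C)C.F[B-](F)(F)F
Why: The oxonium salt should methylate the secondary C3 hydroxyl while the hindered, non-nucleophilic base only takes up HBF4, so the C4 ketone is not enolised and C3 keeps its configuration (Meerwein-salt O-methylation).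

**Step 10**
Reactants: 17 (2R,3R)-2-[2,5-bis(benzyloxy)-4-methoxyphenyl]-3,5,6,7-tetramethoxy-2,3-dihydro-4H-chromen-4-one
Product: 18 (2R,3R)-2-(2,5-dihydroxy-4-methoxyphenyl)-5-hydroxy-3,6,7-trimethoxy-2,3-dihydro-4H-chromen-4-one (target)
Conditions: BCl3 (6 equiv), C6HMe5 (6 equiv), CH2Cl2, −78 → 0 °C, Ar; MeOH then H2O, degassed
Reagents that add atoms: none
Why: BCl3 should cleave the two aryl benzyl ethers at low temperature with pentamethylbenzene as a non-basic trap for the benzyl cation, and cleave the C5 methyl ether selectively because boron chelated between the C4 carbonyl and O5 activates that methyl group toward chloride, whereas the other methyl ethers lack this activation (Lewis-acid ether cleavage with peri-selective demethylation, no stereocentre being touched).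

**Compound list**

1 | 3,4,5-trimethoxyphenol | COc1cc(O)cc(OC)c1OC | starting material
2 | ethyl (2Z)-3-(6-hydroxy-2,3,4-trimethoxyphenyl)prop-2-enoate | CCOC(=O)/C=C\c1c(O)cc(OC)c(OC)c1OC | intermediate
3 | 5,6,7-trimethoxycoumarin | COc1cc2OC(=O)C=Cc2c(OC)c1OC | intermediate
4 | 5,6,7-trimethoxy-2H-chromen-2-ol (racemic lactol) | COc1cc2OC(O)C=Cc2c(OC)c1OC | intermediate
5 | 2-ethoxy-5,6,7-trimethoxy-2H-chromene (racemic) | CCOC1C=Cc2c(OC)c(OC)c(OC)cc2O1 | intermediate
6 | 2-methoxyhydroquinone | COc1cc(O)ccc1O | starting material
7 | 1,4-bis(benzyloxy)-2-methoxybenzene | COc1cc(OCc2ccccc2)ccc1OCc1ccccc1 | intermediate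
8 | 1,4-bis(benzyloxy)-2-bromo-5-methoxybenzene | COc1cc(OCc2ccccc2)c(Br)cc1OCc1ccccc1 | intermediate
9 | [2,5-bis(benzyloxy)-4-methoxyphenyl]lithium | COc1cc(OCc2ccccc2)c([Li])cc1OCc1ccccc1 | intermediate
10 | lithium [2,5-bis(benzyloxy)-4-methoxyphenyl]tri(propan-2-yloxy)borate | [Li+].COc1cc(OCc2ccccc2)c([B-](OC(C)C)(OC(C)C)OC(C)C)cc1OCc1ccccc1 | intermediate
11 | [2,5-bis(benzyloxy)-4-methoxyphenyl]boronic acid | COc1cc(OCc2ccccc2)c(B(O)O)cc1OCc1ccccc1 | intermediate
12 | diethyl [2,5-bis(benzyloxy)-4-methoxyphenyl]boronate | CCOB(OCC)c1cc(OCc2ccccc2)c(OC)cc1OCc1ccccc1 | intermediate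
13 | (2S)-2-[2,5-bis(benzyloxy)-4-methoxyphenyl]-5,6,7-trimethoxy-2H-chromene | COc1cc(OCc2ccccc2)c([C@H]2Oc3cc(OC)c(OC)c(OC)c3C=C2)cc1OCc1ccccc1 | intermediate
14 | cyclic hexavalent osmium glycolate (3,4-O-dioxoosmium ester) of 15 | COc1cc(OCc2ccccc2)c([C@H]2Oc3cc(OC)c(OC)c(OC)c3[C@H](O4)[C@@H]2O[Os]4(=O)=O)cc1OCc1ccccc1 | intermediate
15 | (2R,3S,4S)-2-[2,5-bis(benzyloxy)-4-methoxyphenyl]-5,6,7-trimethoxy-3,4-dihydro-2H-chromene-3,4-diol | COc1cc(OCc2ccccc2)c([C@H]2Oc3cc(OC)c(OC)c(OC)c3[C@H](O)[C@@H]2O)cc1OCc1ccccc1 | intermediate
16 | (2R,3R)-2-[2,5-bis(benzyloxy)-4-methoxyphenyl]-3-hydroxy-5,6,7-trimethoxy-2,3-dihydro-4H-chromen-4-one | COc1cc(OCc2ccccc2)c([C@H]2Oc3cc(OC)c(OC)c(OC)c3C(=O)[C@@H]2O)cc1OCc1ccccc1 | intermediate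
17 | (2R,3R)-2-[2,5-bis(benzyloxy)-4-methoxyphenyl]-3,5,6,7-tetramethoxy-2,3-dihydro-4H-chromen-4-one | COc1cc(OCc2ccccc2)c([C@H]2Oc3cc(OC)c(OC)c(OC)c3C(=O)[C@@H]2OC)cc1OCc1ccccc1 | intermediate
18 | (2R,3R)-2-(2,5-dihydroxy-4-methoxyphenyl)-5-hydroxy-3,6,7-trimethoxy-2,3-dihydro-4H-chromen-4-one | COc1cc(O)c([C@H]2Oc3cc(OC)c(OC)c(O)c3C(=O)[C@@H]2OC)cc1O | target

**Step count and risks**

Total: 10 steps. Longest linear sequence: 8 steps (steps 3 to 10, from 2-methoxyhydroquinone 6); the ring A branch (steps 1, 2, 6 to 10) is 7 steps.

Steps most likely to fail: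

1. Step 6. The ortho-substituted, electron-rich boronate may transfer its aryl group slowly or with poor face selectivity, and the electron-rich flavene may lose enantiopurity through reversible opening of the C2–O1 bond under acid, heat or light. Fallback: the C2–aryl bond is made without asymmetric induction and the enantiomers are separated after the key step. Setting out from 5 and 11, the zerovalent-nickel cross-coupling of chromene acetals with arylboronic acids (Ni(cod)2, PPh3, dioxane–tert-amyl alcohol, 40 °C) should give racemic 2-[2,5-bis(benzyloxy)-4-methoxyphenyl]-5,6,7-trimethoxy-2H-chromene F1. Dihydroxylation under the conditions of step 7 should give the racemic 2,3-trans-3,4-cis diol F2, a configurationally stable compound. Preparative chromatography on a chiral stationary phase then separates the enantiomers, and the route is rejoined at 15.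

2. Step 8. Hydride abstraction may occur at the doubly activated C2–H instead of at C4–H, the pseudo-equatorial C4–H may react sluggishly, or the product may be dehydrogenated further toward the flavonol. Fallback: the order of methylation and oxidation is reversed, so that no chemoselective oxidation is needed. Setting out from 15, Bu2SnO in toluene at reflux with removal of water should give the dibutylstannylene acetal F3. MeI and CsF in DMF should then methylate the equatorial, less hindered O3 to give (2R,3S,4S)-2-[2,5-bis(benzyloxy)-4-methoxyphenyl]-3,5,6,7-tetramethoxy-3,4-dihydro-2H-chromen-4-ol F4. Dess–Martin periodinane with NaHCO3 in CH2Cl2 oxidises the remaining C4 alcohol, and the route is rejoined at 17, bypassing 16 and step 9.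

3. Step 10. The excess Lewis acid needed for debenzylation may remove further methyl groups (at O3 or O6), benzyl cations may alkylate the electron-rich rings, ring C may open at the C2–O1 bond with epimerisation, and the liberated hydroquinone may be oxidised by air. Fallback: the unmasking is split into two orthogonal stages. Setting out from 17, hydrogenolysis (H2, Pd/C, EtOAc, rt) should remove both benzyl groups under neutral conditions to give (2R,3R)-2-(2,5-dihydroxy-4-methoxyphenyl)-3,5,6,7-tetramethoxy-2,3-dihydro-4H-chromen-4-one F5. A limited charge of AlCl3 in MeCN at rt under argon then cleaves only the chelated C5 methyl ether, and the route is rejoined at 18.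

**Further compounds**

F1 | step 6 | racemic 2-[2,5-bis(benzyloxy)-4-methoxyphenyl]-5,6,7-trimethoxy-2H-chromene (both enantiomers) | COc1cc(OCc2ccccc2)c([C@H]2Oc3cc(OC)c(OC)c(OC)c3C=C2)cc1OCc1ccccc1.COc1cc(OCc2ccccc2)c([C@@H]2Oc3cc(OC)c(OC)c(OC)c3C=C2)cc1OCc1ccccc1
F2 | step 6 | racemic 2,3-trans-3,4-cis-2-[2,5-bis(benzyloxy)-4-methoxyphenyl]-5,6,7-trimethoxy-3,4-dihydro-2H-chromene-3,4-diol (both enantiomers) | COc1cc(OCc2ccccc2)c([C@H]2Oc3cc(OC)c(OC)c(OC)c3[C@H](O)[C@@H]2O)cc1OCc1ccccc1.COc1cc(OCc2ccccc2)c([C@@H]2Oc3cc(OC)c(OC)c(OC)c3[C@@H](O)[C@H]2O)cc1OCc1ccccc1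
F3 | step 8 | 3,4-O-dibutylstannylene acetal of 15 | COc1cc(OCc2ccccc2)c([C@H]2Oc3cc(OC)c(OC)c(OC)c3[C@H](O4)[C@@H]2O[Sn]4(CCCC)CCCC)cc1OCc1ccccc1
F4 | step 8 | (2R,3S,4S)-2-[2,5-bis(benzyloxy)-4-methoxyphenyl]-3,5,6,7-tetramethoxy-3,4-dihydro-2H-chromen-4-ol | COc1cc(OCc2ccccc2)c([C@H]2Oc3cc(OC)c(OC)c(OC)c3[C@H](O)[C@@H]2OC)cc1OCc1ccccc1
F5 | step 10 | (2R,3R)-2-(2,5-dihydroxy-4-methoxyphenyl)-3,5,6,7-tetramethoxy-2,3-dihydro-4H-chromen-4-one | COc1cc(O)c([C@H]2Oc3cc(OC)c(OC)c(OC)c3C(=O)[C@@H]2OC)cc1O
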